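**Retrosynthetic overview**

1. The furan ring is cut last, at O1–C2 and C3a–C3, to iodoresorcinol 13 (ring A) and arylacetylene 19 (ring B). Forward: Sonogashira coupling, then 5-endo closure of O1 onto the alkyne.
2. The plan rests on the C7 substituent: a benzylic CH (Cα) that carries CH3 and is bonded to C(CH3)=CH2. Cutting Cα–CH3 with allylic transposition gives the (E)-3-aryl-2-methylallyl chloride 8 and MeMgBr 9, so one copper-catalysed SN2' step makes the stereocenter and the isopropenyl group together.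
3. C7 lies between two oxygen-bearing carbons (C7a–O1 and C6–OH). Both of these oxygens are carried as MOM ethers and the C4 oxygen as a TIPS ether, so the two free positions of ring A are equivalent for iodination and only an oxygen ortho to the side chain can become O1.
4. Chloride 8 comes from 2,4,6-trihydroxybenzaldehyde 1 (silylation, MOM, Wittig, reduction, chlorination). Alkyne 19 comes from 3,5-dihydroxybenzaldehyde 14 (MOM, 2,6-dibromination, double Stille prenylation, Ohira–Bestmann).
5. Ring order: rings A and B are bought as benzene rings, the furan ring is formed in step 13, and the MOM and TIPS groups are then removed without protic acid.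

Key step: step 6

Assumption: the facial sense of the copper/phosphoramidite catalyst on 8 is taken to follow that of 2-methylcinnamyl chloride; both ligand antipodes are available and the one that gives (R)-10 is retained.

**Route**

Step 1
Reactants: 1 2,4,6-trihydroxybenzaldehyde
Product: 2 2,6-dihydroxy-4-[(triisopropylsilyl)oxy]benzaldehyde
Conditions: i-Pr3SiCl (1.05 equiv), imidazole, DMF, −20 → 0 °C
Reagents that add atoms: chlorotriisopropylsilane, CC(C)[Si](Cl)(C(C)C)C(C)C
Why: Regioselective silylation: the 4-OH, para to the formyl group, is the most acidic hydroxyl and the only one neither flanked by nor hydrogen-bonded to the aldehyde, so one equivalent of the bulky silyl chloride should go there and mark the future C4 oxygen as different from the two ortho oxygens.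

Step 2
Reactants: 2 2,6-dihydroxy-4-[(triisopropylsilyl)oxy]benzaldehyde
Product: 3 2,6-bis(methoxymethoxy)-4-[(triisopropylsilyl)oxy]benzaldehyde
Conditions: NaH (2.4 equiv), MOMCl (2.6 equiv), DMF, 0 °C → rt
Reagents that add atoms: chloromethyl methyl ether, COCCl
Why: O-Alkylation of both sodium phenoxides with MOMCl (Williamson type); NaH is used because one hydroxyl is hydrogen-bonded to the aldehyde, and the aryl TIPS ether tolerates these conditions.

Step 3
Reactants: 3 2,6-bis(methoxymethoxy)-4-[(triisopropylsilyl)oxy]benzaldehyde; 4 ethyl 2-(triphenylphosphoranylidene)propanoate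
Product: 5 ethyl (E)-3-{2,6-bis(methoxymethoxy)-4-[(triisopropylsilyl)oxy]phenyl}-2-methylprop-2-enoate
Conditions: 4 (1.8 equiv), toluene, 110 °C
Reagents that add atoms: ethyl 2-(triphenylphosphoranylidene)propanoate (4), CCOC(=O)C(C)=P(c1ccccc1)(c1ccccc1)c1ccccc1
Why: Wittig olefination with a stabilised α-methyl ylide, which should react with the hindered, electron-rich aldehyde on heating and give the E-trisubstituted enoate.

Step 4
Reactants: 5 ethyl (E)-3-{2,6-bis(methoxymethoxy)-4-[(triisopropylsilyl)oxy]phenyl}-2-methylprop-2-enoate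
Product: 6 (E)-3-{2,6-bis(methoxymethoxy)-4-[(triisopropylsilyl)oxy]phenyl}-2-methylprop-2-en-1-ol
Conditions: i-Bu2AlH (2.5 equiv), CH2Cl2, −78 °C; aqueous sodium potassium tartrate
Reagents that add atoms: none
Why: 1,2-Reduction of the conjugated ester by i-Bu2AlH at low temperature leaves the alkene geometry, the MOM acetals and the aryl silyl ether untouched.

Step 5
Reactants: 6 (E)-3-{2,6-bis(methoxymethoxy)-4-[(triisopropylsilyl)oxy]phenyl}-2-methylprop-2-en-1-ol
Product: 8 (E)-[4-(3-chloro-2-methylprop-1-enyl)-3,5-bis(methoxymethoxy)phenoxy]triisopropylsilane, via allylic mesylate 7 (not isolated)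
Conditions: MsCl, Et3N, THF, 0 °C; then LiCl (5 equiv), 0 °C → rt; used crude
Reagents that add atoms: methanesulfonyl chloride, CS(=O)(=O)Cl (stays only in 7); lithium chloride, [Li+].[Cl-]
Why: Mesylation followed by SN2 displacement with chloride (Collington–Meyers-type allylic chlorination) under non-acidic conditions should give the primary conjugated chloride with the E geometry kept; the labile product is used at once.

Step 6
Reactants: 8 (E)-[4-(3-chloro-2-methylprop-1-enyl)-3,5-bis(methoxymethoxy)phenoxy]triisopropylsilane; 9 methylmagnesium bromide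
Product: 10 (R)-[3,5-bis(methoxymethoxy)-4-(3-methylbut-3-en-2-yl)phenoxy]triisopropylsilane
Conditions: copper thiophene-2-carboxylate CuO2CC4H3S (5 mol%), phosphoramidite L* (6 mol%; from 1,1'-binaphthyl-2,2'-diol and bis[1-(2-methoxyphenyl)ethyl]amine, single enantiomer), CH2Cl2, −78 °C; MeMgBr (3 M in Et2O, 1.3 equiv) added over 3 h
Reagents that add atoms: methylmagnesium bromide (9), C[Mg]Br
Why: MeMgBr transmetalates to the ligand-bound monovalent copper, and the resulting chiral methylcopper–magnesium species binds the alkene of 8 and adds anti to the C–Cl bond at the benzylic γ-carbon, giving a σ-allyl trivalent copper that reductively eliminates to form Cα–CH3 while the double bond moves into the C(CH3)=CH2 position. The closest known reaction is the copper-catalysed enantioselective SN2' alkylation of (E)-3-aryl-2-methylallyl (2-methylcinnamyl) chlorides with Grignard reagents under phosphoramidite ligation. No ring is closed. The new stereocenter Cα is set by the chiral ligand on copper, which selects the alkene face; the ligand antipode that gives (R) is used. The step needs SN2' over SN2 selectivity, which should be secured by the primary chloride on a trisubstituted alkene, by slow Grignard addition in CH2Cl2 at −78 °C, and by ortho MOM ethers that are smaller than silyl ethers at the hindered benzylic carbon. The fixed E geometry from step 3 gives a single alkene isomer, which high enantioselectivity requires.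

Step 7
Reactants: 10 (R)-[3,5-bis(methoxymethoxy)-4-(3-methylbut-3-en-2-yl)phenoxy]triisopropylsilane
Product: 11 (R)-[2-iodo-3,5-bis(methoxymethoxy)-4-(3-methylbut-3-en-2-yl)phenoxy]triisopropylsilane
Conditions: N-iodosuccinimide (1.05 equiv), NaHCO3, MeCN, 0 °C, dark
Reagents that add atoms: N-iodosuccinimide, O=C1CCC(=O)N1I
Why: Electrophilic aromatic iodination of the trioxygenated ring; the two free ring positions are interconverted by rotation about the aryl–Cα bond, so only one mono-iodide can form, and with all phenols capped no hydroxyl can trap an iodonium ion on the isopropenyl group.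

Step 8
Reactants: 11 (R)-[2-iodo-3,5-bis(methoxymethoxy)-4-(3-methylbut-3-en-2-yl)phenoxy]triisopropylsilane
Product: 13 (R)-4-iodo-2-(3-methylbut-3-en-2-yl)-5-[(triisopropylsilyl)oxy]benzene-1,3-diol, via bis(trimethylsilyl) ether 12 (not isolated)
Conditions: Me3SiOTf (4 equiv), 2,2'-bipyridyl (6 equiv), MeCN, 0 °C → rt; then H2O, rt
Reagents that add atoms: trimethylsilyl trifluoromethanesulfonate, C[Si](C)(C)OS(=O)(=O)C(F)(F)F (silicon stays only in 12)
Why: Silyl triflate/2,2'-bipyridyl cleavage of aromatic MOM ethers goes through the aryl trimethylsilyl ethers, which water hydrolyses, so no protic acid meets the isopropenyl group, the aryl iodide or the TIPS ether.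

Step 9
Reactants: 14 3,5-dihydroxybenzaldehyde
Product: 15 3,5-bis(methoxymethoxy)benzaldehyde
Conditions: MOMCl (2.6 equiv), i-Pr2NEt, CH2Cl2, 0 °C → rt
Reagents that add atoms: chloromethyl methyl ether, COCCl
Why: Standard MOM protection of two unhindered phenols with MOMCl and an amine base.

Step 10
Reactants: 15 3,5-bis(methoxymethoxy)benzaldehyde
Product: 16 2,6-dibromo-3,5-bis(methoxymethoxy)benzaldehyde
Conditions: N-bromosuccinimide (2.2 equiv), DMF, 0 °C → 40 °C
Reagents that add atoms: N-bromosuccinimide, O=C1CCC(=O)N1Br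
Why: Electrophilic bromination at C2 and C6, each ortho to one MOM ether and para to the other, as in the known 2,6-dihalogenation of 3,5-dialkoxybenzaldehydes; the position between the two oxygens is the less reactive one.

Step 11
Reactants: 16 2,6-dibromo-3,5-bis(methoxymethoxy)benzaldehyde; 17 tributyl(3-methylbut-2-enyl)stannane
Product: 18 3,5-bis(methoxymethoxy)-2,6-bis(3-methylbut-2-enyl)benzaldehyde
Conditions: 17 (2.6 equiv), Pd(PPh3)4 (10 mol%), DMF, 95 °C, argon
Reagents that add atoms: tributyl(3-methylbut-2-enyl)stannane (17), CCCC[Sn](CCCC)(CCCC)CC=C(C)C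
Why: Twofold Migita–Kosugi–Stille coupling at C–Br bonds activated by the ortho formyl group; the allyl unit passes through an η3-prenyl palladium intermediate that should reductively eliminate at its unsubstituted CH2 end to give the linear prenyl groups.

Step 12
Reactants: 18 3,5-bis(methoxymethoxy)-2,6-bis(3-methylbut-2-enyl)benzaldehyde
Product: 19 3-ethynyl-1,5-bis(methoxymethoxy)-2,4-bis(3-methylbut-2-enyl)benzene
Conditions: dimethyl (1-diazo-2-oxopropyl)phosphonate (1.5 equiv), K2CO3, MeOH, 0 °C → rt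
Reagents that add atoms: dimethyl (1-diazo-2-oxopropyl)phosphonate, COP(=O)(OC)C(=[N+]=[N-])C(C)=O
Why: Seyferth–Gilbert homologation with the Ohira–Bestmann reagent turns the aldehyde into the terminal alkyne under mild base that the MOM ethers and prenyl groups tolerate.

Step 13
Reactants: 13 (R)-4-iodo-2-(3-methylbut-3-en-2-yl)-5-[(triisopropylsilyl)oxy]benzene-1,3-diol; 19 3-ethynyl-1,5-bis(methoxymethoxy)-2,4-bis(3-methylbut-2-enyl)benzene
Product: 21 (R)-2-[3,5-bis(methoxymethoxy)-2,6-bis(3-methylbut-2-enyl)phenyl]-7-(3-methylbut-3-en-2-yl)-4-[(triisopropylsilyl)oxy]-1-benzofuran-6-ol, via o-alkynylphenol 20 (not isolated)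
Conditions: PdCl2(PPh3)2 (5 mol%), CuI (10 mol%), Et3N, DMF, 25 → 70 °C, argon
Reagents that add atoms: none
Why: Sonogashira coupling gives o-alkynylphenol 20, whose hydroxyl next to the alkyne (the only free oxygen beside it, the other neighbour being the TIPS ether) should add 5-endo-dig under copper/palladium activation (Castro–Stephens/Larock-type heteroannulation) to close the furan ring with the side chain at C7.

Step 14
Reactants: 21 (R)-2-[3,5-bis(methoxymethoxy)-2,6-bis(3-methylbut-2-enyl)phenyl]-7-(3-methylbut-3-en-2-yl)-4-[(triisopropylsilyl)oxy]-1-benzofuran-6-ol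
Product: 23 (R)-5-{6-hydroxy-7-(3-methylbut-3-en-2-yl)-4-[(triisopropylsilyl)oxy]-1-benzofuran-2-yl}-4,6-bis(3-methylbut-2-enyl)benzene-1,3-diol, via tris(trimethylsilyl) ether 22 (not isolated)
Conditions: Me3SiOTf (6 equiv), 2,2'-bipyridyl (9 equiv), MeCN, 0 °C → rt; then H2O, rt
Reagents that add atoms: trimethylsilyl trifluoromethanesulfonate, C[Si](C)(C)OS(=O)(=O)C(F)(F)F (silicon stays only in 22)
Why: The same silyl triflate/2,2'-bipyridyl MOM cleavage as in step 8 (the free 6-OH is silylated in passing and released by water), chosen because protic acid could add the ring B phenols to the prenyl groups and the 6-OH to the isopropenyl group.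

Step 15
Reactants: 23 (R)-5-{6-hydroxy-7-(3-methylbut-3-en-2-yl)-4-[(triisopropylsilyl)oxy]-1-benzofuran-2-yl}-4,6-bis(3-methylbut-2-enyl)benzene-1,3-diol
Product: 24 (R)-2-[3,5-dihydroxy-2,6-bis(3-methylbut-2-enyl)phenyl]-7-(3-methylbut-3-en-2-yl)-1-benzofuran-4,6-diol
Conditions: Bu4NF (1.2 equiv), AcOH (1.2 equiv), THF, 0 °C, argon
Reagents that add atoms: none
Why: Fluoride cleavage of the aryl TIPS ether with acetic acid-buffered Bu4NF, which should keep the polyphenol from standing as an air-sensitive phenoxide and leaves the alkenes and the stereocenter alone.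

**Compound list**

1 | 2,4,6-trihydroxybenzaldehyde | O=Cc1c(O)cc(O)cc1O | starting material
2 | 2,6-dihydroxy-4-[(triisopropylsilyl)oxy]benzaldehyde | O=Cc1c(O)cc(O[Si](C(C)C)(C(C)C)C(C)C)cc1O | intermediate
3 | 2,6-bis(methoxymethoxy)-4-[(triisopropylsilyl)oxy]benzaldehyde | O=Cc1c(OCOC)cc(O[Si](C(C)C)(C(C)C)C(C)C)cc1OCOC | intermediate
4 | ethyl 2-(triphenylphosphoranylidene)propanoate | CCOC(=O)C(C)=P(c1ccccc1)(c1ccccc1)c1ccccc1 | starting material
5 | ethyl (E)-3-{2,6-bis(methoxymethoxy)-4-[(triisopropylsilyl)oxy]phenyl}-2-methylprop-2-enoate | CCOC(=O)/C(C)=C/c1c(OCOC)cc(O[Si](C(C)C)(C(C)C)C(C)C)cc1OCOC | intermediate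
6 | (E)-3-{2,6-bis(methoxymethoxy)-4-[(triisopropylsilyl)oxy]phenyl}-2-methylprop-2-en-1-ol | OC/C(C)=C/c1c(OCOC)cc(O[Si](C(C)C)(C(C)C)C(C)C)cc1OCOC | intermediate
7 | (E)-3-{2,6-bis(methoxymethoxy)-4-[(triisopropylsilyl)oxy]phenyl}-2-methylprop-2-enyl methanesulfonate | CS(=O)(=O)OC/C(C)=C/c1c(OCOC)cc(O[Si](C(C)C)(C(C)C)C(C)C)cc1OCOC | intermediate (not isolated)
8 | (E)-[4-(3-chloro-2-methylprop-1-enyl)-3,5-bis(methoxymethoxy)phenoxy]triisopropylsilane | ClC/C(C)=C/c1c(OCOC)cc(O[Si](C(C)C)(C(C)C)C(C)C)cc1OCOC | intermediate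
9 | methylmagnesium bromide | C[Mg]Br | starting material
10 | (R)-[3,5-bis(methoxymethoxy)-4-(3-methylbut-3-en-2-yl)phenoxy]triisopropylsilane | C=C(C)[C@@H](C)c1c(OCOC)cc(O[Si](C(C)C)(C(C)C)C(C)C)cc1OCOC | intermediate
11 | (R)-[2-iodo-3,5-bis(methoxymethoxy)-4-(3-methylbut-3-en-2-yl)phenoxy]triisopropylsilane | C=C(C)[C@@H](C)c1c(OCOC)cc(O[Si](C(C)C)(C(C)C)C(C)C)c(I)c1OCOC | intermediate
12 | (R)-[2-iodo-4-(3-methylbut-3-en-2-yl)-3,5-bis(trimethylsilyloxy)phenoxy]triisopropylsilane | C=C(C)[C@@H](C)c1c(O[Si](C)(C)C)cc(O[Si](C(C)C)(C(C)C)C(C)C)c(I)c1O[Si](C)(C)C | intermediate (not isolated)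
13 | (R)-4-iodo-2-(3-methylbut-3-en-2-yl)-5-[(triisopropylsilyl)oxy]benzene-1,3-diol | C=C(C)[C@@H](C)c1c(O)cc(O[Si](C(C)C)(C(C)C)C(C)C)c(I)c1O | intermediate
14 | 3,5-dihydroxybenzaldehyde | O=Cc1cc(O)cc(O)c1 | starting material
15 | 3,5-bis(methoxymethoxy)benzaldehyde | O=Cc1cc(OCOC)cc(OCOC)c1 | intermediate
16 | 2,6-dibromo-3,5-bis(methoxymethoxy)benzaldehyde | O=Cc1c(Br)c(OCOC)cc(OCOC)c1Br | intermediate
17 | tributyl(3-methylbut-2-enyl)stannane | CCCC[Sn](CCCC)(CCCC)CC=C(C)C | starting material
18 | 3,5-bis(methoxymethoxy)-2,6-bis(3-methylbut-2-enyl)benzaldehyde | O=Cc1c(CC=C(C)C)c(OCOC)cc(OCOC)c1CC=C(C)C | intermediate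
19 | 3-ethynyl-1,5-bis(methoxymethoxy)-2,4-bis(3-methylbut-2-enyl)benzene | C#Cc1c(CC=C(C)C)c(OCOC)cc(OCOC)c1CC=C(C)C | intermediate
20 | (R)-4-{[3,5-bis(methoxymethoxy)-2,6-bis(3-methylbut-2-enyl)phenyl]ethynyl}-2-(3-methylbut-3-en-2-yl)-5-[(triisopropylsilyl)oxy]benzene-1,3-diol | C=C(C)[C@@H](C)c1c(O)cc(O[Si](C(C)C)(C(C)C)C(C)C)c(C#Cc2c(CC=C(C)C)c(OCOC)cc(OCOC)c2CC=C(C)C)c1O | intermediate (not isolated)
21 | (R)-2-[3,5-bis(methoxymethoxy)-2,6-bis(3-methylbut-2-enyl)phenyl]-7-(3-methylbut-3-en-2-yl)-4-[(triisopropylsilyl)oxy]-1-benzofuran-6-ol | C=C(C)[C@@H](C)c1c(O)cc(O[Si](C(C)C)(C(C)C)C(C)C)c2cc(-c3c(CC=C(C)C)c(OCOC)cc(OCOC)c3CC=C(C)C)oc12 | intermediate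
22 | (R)-{[2-[2,6-bis(3-methylbut-2-enyl)-3,5-bis(trimethylsilyloxy)phenyl]-7-(3-methylbut-3-en-2-yl)-6-(trimethylsilyloxy)-1-benzofuran-4-yl]oxy}triisopropylsilane | C=C(C)[C@@H](C)c1c(O[Si](C)(C)C)cc(O[Si](C(C)C)(C(C)C)C(C)C)c2cc(-c3c(CC=C(C)C)c(O[Si](C)(C)C)cc(O[Si](C)(C)C)c3CC=C(C)C)oc12 | intermediate (not isolated)
23 | (R)-5-{6-hydroxy-7-(3-methylbut-3-en-2-yl)-4-[(triisopropylsilyl)oxy]-1-benzofuran-2-yl}-4,6-bis(3-methylbut-2-enyl)benzene-1,3-diol | C=C(C)[C@@H](C)c1c(O)cc(O[Si](C(C)C)(C(C)C)C(C)C)c2cc(-c3c(CC=C(C)C)c(O)cc(O)c3CC=C(C)C)oc12 | intermediate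
24 | (R)-2-[3,5-dihydroxy-2,6-bis(3-methylbut-2-enyl)phenyl]-7-(3-methylbut-3-en-2-yl)-1-benzofuran-4,6-diol | C=C(C)[C@@H](C)c1c(O)cc(O)c2cc(-c3c(CC=C(C)C)c(O)cc(O)c3CC=C(C)C)oc12 | target

**Step count**

Total: 15 steps. Longest linear sequence: 11 steps (steps 1–8 and 13–15); steps 9–12 make the ring B alkyne.

**Steps most likely to fail**

Step 6. Methyl transfer may go SN2 to the linear achiral product, or with poor facial selectivity, because the benzylic carbon sits between two ortho oxygens and the aryl ring is twisted out of conjugation. Ionisation of the electron-rich allylic chloride could add a racemic pathway.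

Step 13. Oxidative addition into the electron-rich C–I bond flanked by OH and OTIPS may be slow, so alkyne homocoupling, hydrodeiodination or oxidation of the free resorcinol could compete, and palladium hydride species could move the isopropenyl double bond. The fallback sets out from the protected iodide 11 and alkyne 19 and separates coupling from ring closure. Sonogashira coupling (PdCl2(PPh3)2, CuI, Et3N, THF, 50 °C) gives (R)-{2-{[3,5-bis(methoxymethoxy)-2,6-bis(3-methylbut-2-enyl)phenyl]ethynyl}-3,5-bis(methoxymethoxy)-4-(3-methylbut-3-en-2-yl)phenoxy}triisopropylsilane F3. Me3SiOTf/2,2'-bipyridyl in MeCN converts all four MOM ethers into the tetrakis(trimethylsilyl) ether (R)-{2-{[2,6-bis(3-methylbut-2-enyl)-3,5-bis(trimethylsilyloxy)phenyl]ethynyl}-4-(3-methylbut-3-en-2-yl)-3,5-bis(trimethylsilyloxy)phenoxy}triisopropylsilane F4, which is not isolated. Water then releases (R)-4-{[3,5-dihydroxy-2,6-bis(3-methylbut-2-enyl)phenyl]ethynyl}-2-(3-methylbut-3-en-2-yl)-5-[(triisopropylsilyl)oxy]benzene-1,3-diol F5. Base-mediated 5-endo-dig hydroalkoxylation (Cs2CO3, DMF, 60 °C) by the only hydroxyl next to the alkyne closes the furan ring and returns to the route at 23.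

Step 8. Iodine may be lost from the very electron-rich ring (protodeiodination or iodine transfer) while the MOM ethers are exchanged for silyl ethers and hydrolysed. The fallback sets out from 10 and reverses the order, so that no aryl iodide is present during MOM cleavage. Me3SiOTf/2,2'-bipyridyl in MeCN gives the bis(trimethylsilyl) ether (R)-[4-(3-methylbut-3-en-2-yl)-3,5-bis(trimethylsilyloxy)phenoxy]triisopropylsilane F1, not isolated. Water releases (R)-2-(3-methylbut-3-en-2-yl)-5-[(triisopropylsilyl)oxy]benzene-1,3-diol F2. The symmetric resorcinol is then mono-iodinated with N-iodosuccinimide (0.95 equiv, CH2Cl2, −78 °C), where ring substitution should outrun iodoetherification of the isopropenyl group. The route is rejoined at 13.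

**Further compounds**

F1 | step 8 | (R)-[4-(3-methylbut-3-en-2-yl)-3,5-bis(trimethylsilyloxy)phenoxy]triisopropylsilane | C=C(C)[C@@H](C)c1c(O[Si](C)(C)C)cc(O[Si](C(C)C)(C(C)C)C(C)C)cc1O[Si](C)(C)C
F2 | step 8 | (R)-2-(3-methylbut-3-en-2-yl)-5-[(triisopropylsilyl)oxy]benzene-1,3-diol | C=C(C)[C@@H](C)c1c(O)cc(O[Si](C(C)C)(C(C)C)C(C)C)cc1O
F3 | step 13 | (R)-{2-{[3,5-bis(methoxymethoxy)-2,6-bis(3-methylbut-2-enyl)phenyl]ethynyl}-3,5-bis(methoxymethoxy)-4-(3-methylbut-3-en-2-yl)phenoxy}triisopropylsilane | C=C(C)[C@@H](C)c1c(OCOC)cc(O[Si](C(C)C)(C(C)C)C(C)C)c(C#Cc2c(CC=C(C)C)c(OCOC)cc(OCOC)c2CC=C(C)C)c1OCOC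
F4 | step 13 | (R)-{2-{[2,6-bis(3-methylbut-2-enyl)-3,5-bis(trimethylsilyloxy)phenyl]ethynyl}-4-(3-methylbut-3-en-2-yl)-3,5-bis(trimethylsilyloxy)phenoxy}triisopropylsilane | C=C(C)[C@@H](C)c1c(O[Si](C)(C)C)cc(O[Si](C(C)C)(C(C)C)C(C)C)c(C#Cc2c(CC=C(C)C)c(O[Si](C)(C)C)cc(O[Si](C)(C)C)c2CC=C(C)C)c1O[Si](C)(C)C
F5 | step 13 | (R)-4-{[3,5-dihydroxy-2,6-bis(3-methylbut-2-enyl)phenyl]ethynyl}-2-(3-methylbut-3-en-2-yl)-5-[(triisopropylsilyl)oxy]benzene-1,3-diol | C=C(C)[C@@H](C)c1c(O)cc(O[Si](C(C)C)(C(C)C)C(C)C)c(C#Cc2c(CC=C(C)C)c(O)cc(O)c2CC=C(C)C)c1O
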